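**Retrosynthetic overview**
1. 20 ⇐ tetramethyl ether 19 ⇐ cross-conjugated dienone 17 + aryl Grignard reagent 18 (copper-catalysed 1,4-addition at C6, anti to the C5 aryl group, gives the trans pair).
2. 17 ⇐ enone 15 (α′-dehydrogenation) ⇐ enone 11 (1,2-addition of styryllithium, then oxidative 1,3-transposition: the old carbonyl carbon becomes C3, the old β-carbon becomes C1).
3. 11 ⇐ symmetric cyclohepta-2,6-dienone 9 + boronic acid 10 (enantioselective rhodium-catalysed mono-arylation sets C5).
4. 9 ⇐ tropinone 6 (methylation and double β-elimination remove the nitrogen) ⇐ 1 + 2 + 3 (double Mannich reaction).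
5. Ring order: the pyrrolidine and piperidinone rings of 6, and with them the seven-membered carbocycle, close together in step 1; the nitrogen bridge is only a template and is cut out in step 2; no other ring is formed.

Numbering: ring atoms are numbered as in the target (C1 = C=O, C3 styryl, C5 3,5-dioxygenated aryl, C6 3,4-dioxygenated aryl).

Assumption: the facial sense of the rhodium/BINAP addition to 9 is taken from the known result for cyclohept-2-en-1-one ((S)-BINAP gives the (S)-3-aryl ketone), so (R)-BINAP is used; if 9 responded with the opposite sense, (S)-BINAP would be used instead.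

**Step 1**
Reactants: 1 2,5-dimethoxytetrahydrofuran; 2 methylamine (40% in water); 3 3-oxopentanedioic acid (acetonedicarboxylic acid)
Product: 6 tropinone (8-methyl-8-azabicyclo[3.2.1]octan-3-one; meso), via butanedial 4 (not isolated), via tropinone-2,4-dicarboxylic acid 5 (not isolated)
Conditions: HCl (cat.), H2O, 70 °C, 20 min; then 2, 3, Na2HPO4–citric acid buffer pH 5, 25 °C, 48 h; then 60 °C, 1 h
Reagents that add atoms: none
Why: Robinson–Schöpf double Mannich reaction: 4 and 2 give a cyclic iminium ion that is attacked twice by the doubly activated methylene carbons of 3, which closes the pyrrolidine and the piperidinone ring (and so the seven-membered carbocycle) in one operation, and the two β-keto acid groups of 5 then lose CO2; the bridgeheads are necessarily cis, so 6 is meso and no stereochemical choice arises.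

**Step 2**
Reactants: 6 tropinone
Product: 9 cyclohepta-2,6-dien-1-one, via tropinone methiodide 7 (not isolated), via 6-(dimethylamino)cyclohept-2-en-1-one 8 (not isolated)
Conditions: MeI, acetone, 25 °C; evaporate; then NaHCO3, H2O, 95 °C, product carried over with steam
Reagents that add atoms: none
Why: Exhaustive methylation and two successive E1cB eliminations (Hofmann-type, retro-aza-Michael) of the β-ammonium and then the β-amino ketone cut the nitrogen bridge out and leave the symmetric cross-conjugated dienone, a known degradation of tropinone; no stereocenter is present.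

**Step 3**
Reactants: 9 cyclohepta-2,6-dien-1-one (3 equiv); 10 (3,5-dimethoxyphenyl)boronic acid
Product: 11 (6R)-6-(3,5-dimethoxyphenyl)cyclohept-2-en-1-one
Conditions: [Rh(OH)((R)-BINAP)]2 (1.5 mol%), dioxane/H2O 10:1, 35 °C
Reagents that add atoms: none
Why: Hayashi–Miyaura asymmetric 1,4-addition: the two enone units of 9 are equivalent by symmetry, so only face selection matters, and the aryl–rhodium/(R)-BINAP species delivers the aryl group to one face to set the benzylic center (later C5) as R; the excess of 9 holds the reaction at mono-addition and the neutral medium leaves the second enone in place.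

**Step 4**
Reactants: 11 (6R)-6-(3,5-dimethoxyphenyl)cyclohept-2-en-1-one; 12 [(E)-2-bromoethenyl]benzene
Product: 14 (6R)-6-(3,5-dimethoxyphenyl)-1-[(E)-2-phenylethenyl]cyclohept-2-en-1-ol (both C1 epimers), via (E)-styryllithium 13 (not isolated)
Conditions: 12, t-BuLi (2 equiv), Et2O, −78 °C; then 11, −78 °C; H2O
Reagents that add atoms: none
Why: Bromine–lithium exchange gives the alkenyllithium with retention of the E geometry and this hard nucleophile adds 1,2 to the enone carbonyl (organolithium carbonyl addition); the new carbinol center forms as a mixture, which is harmless because it becomes sp2 in step 5, and C6 is untouched.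

**Step 5**
Reactants: 14 (6R)-6-(3,5-dimethoxyphenyl)-1-[(E)-2-phenylethenyl]cyclohept-2-en-1-ol
Product: 15 (5R)-5-(3,5-dimethoxyphenyl)-3-[(E)-2-phenylethenyl]cyclohept-2-en-1-one
Conditions: (C5H5NH)[CrO3Cl] (3 equiv), 4 Å molecular sieves, CH2Cl2, 25 °C
Reagents that add atoms: pyridinium chlorochromate, [O-][Cr](=O)(=O)Cl.c1cc[nH+]cc1 (one of its oxo oxygens becomes the carbonyl oxygen; the hydroxyl oxygen of 14 leaves on chromium)
Why: Dauben–Babler oxidative 1,3-transposition: the tertiary chromate ester shifts by [3,3] rearrangement to the ring allylic terminus, the isomer that keeps the phenyl–diene conjugation, and is oxidised there by hexavalent chromium, so the carbonyl appears two carbons away and the styryl group ends on the β-carbon; the aryl-bearing center is not involved and stays R.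

**Step 6**
Reactants: 15 (5R)-5-(3,5-dimethoxyphenyl)-3-[(E)-2-phenylethenyl]cyclohept-2-en-1-one
Product: 17 (5S)-5-(3,5-dimethoxyphenyl)-3-[(E)-2-phenylethenyl]cyclohepta-2,6-dien-1-one, via trimethylsilyl dienol ether 16 (not isolated)
Conditions: LiN(iPr)2, THF, −78 °C; Me3SiCl; solvent change; then Pd(OAc)2 (1.05 equiv), MeCN, 25 °C
Reagents that add atoms: none
Why: Saegusa–Ito dehydrogenation: LiN(iPr)2 removes the kinetic α′-proton at C7 rather than the vinylogous γ-proton at C4, and divalent palladium turns the silyl dienol ether 16 into the second enone by β-hydride elimination; C5 keeps its geometry (the descriptor changes to S only because C6 now outranks C4).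

**Step 7**
Reactants: 17 (5S)-5-(3,5-dimethoxyphenyl)-3-[(E)-2-phenylethenyl]cyclohepta-2,6-dien-1-one; 18 (3,4-dimethoxyphenyl)magnesium bromide (0.5 M in THF)
Product: 19 (5S,6S)-6-(3,4-dimethoxyphenyl)-5-(3,5-dimethoxyphenyl)-3-[(E)-2-phenylethenyl]cyclohept-2-en-1-one
Conditions: 18 (2 equiv), CuBr·SMe2 (10 mol%), THF, −78 to −40 °C; NH4Cl (aq.)
Reagents that add atoms: none
Why: Copper-catalysed conjugate addition of a Grignard reagent (organocuprate 1,4-addition): the aryl group adds to the unsubstituted β-carbon C6 of the less hindered enone from the face opposite to the aryl group on the adjacent carbon C5, which sets C6 as S and the two aryl groups trans (1,2-induction), while the β,β-disubstituted styryl enone does not react.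

**Step 8**
Reactants: 19 (5S,6S)-6-(3,4-dimethoxyphenyl)-5-(3,5-dimethoxyphenyl)-3-[(E)-2-phenylethenyl]cyclohept-2-en-1-one
Product: 20 (5S,6S)-6-(3,4-dihydroxyphenyl)-5-(3,5-dihydroxyphenyl)-3-[(E)-2-phenylethenyl]cyclohept-2-en-1-one (CNP0400050.1)
Conditions: BBr3 (8 equiv), CH2Cl2, −78 to 0 °C; then H2O
Reagents that add atoms: none
Why: Lewis acid cleavage of aryl methyl ethers: BBr3 binds each ether oxygen, bromide removes the methyl group by SN2 and hydrolysis of the aryl borates frees the four phenols; neither stereocenter has an acidic hydrogen under these conditions and the dienone lacks the divinyl ketone unit needed for a Nazarov closure, so at low temperature the carbon skeleton should be left alone.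

**Compound list**
1 | 2,5-dimethoxytetrahydrofuran (cis/trans mixture) | COC1CCC(OC)O1 | starting material
2 | methylamine | CN | starting material
3 | 3-oxopentanedioic acid (acetonedicarboxylic acid) | OC(=O)CC(=O)CC(=O)O | starting material
4 | butanedial (succinaldehyde) | O=CCCC=O | intermediate
5 | tropinone-2,4-dicarboxylic acid (8-methyl-3-oxo-8-azabicyclo[3.2.1]octane-2,4-dicarboxylic acid; cis-bridged, C2/C4 epimers) | CN1[C@@H]2CC[C@H]1C(C(=O)O)C(=O)C2C(=O)O | intermediate
6 | tropinone ((1R,5S)-8-methyl-8-azabicyclo[3.2.1]octan-3-one; meso) | CN1[C@@H]2CC[C@H]1CC(=O)C2 | intermediate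
7 | tropinone methiodide ((1R,5S)-8,8-dimethyl-3-oxo-8-azoniabicyclo[3.2.1]octane iodide) | C[N+]1(C)[C@@H]2CC[C@H]1CC(=O)C2.[I-] | intermediate
8 | 6-(dimethylamino)cyclohept-2-en-1-one (racemic) | CN(C)C1CCC=CC(=O)C1 | intermediate
9 | cyclohepta-2,6-dien-1-one | O=C1C=CCCC=C1 | intermediate
10 | (3,5-dimethoxyphenyl)boronic acid | COc1cc(OC)cc(c1)B(O)O | starting material
11 | (6R)-6-(3,5-dimethoxyphenyl)cyclohept-2-en-1-one | O=C1C[C@H](c2cc(OC)cc(OC)c2)CCC=C1 | intermediate
12 | [(E)-2-bromoethenyl]benzene ((E)-β-bromostyrene) | Br/C=C/c1ccccc1 | starting material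
13 | [(E)-2-phenylethenyl]lithium ((E)-styryllithium) | [Li]/C=C/c1ccccc1 | intermediate
14 | (6R)-6-(3,5-dimethoxyphenyl)-1-[(E)-2-phenylethenyl]cyclohept-2-en-1-ol (both C1 epimers) | OC1(/C=C/c2ccccc2)C[C@H](c2cc(OC)cc(OC)c2)CCC=C1 | intermediate
15 | (5R)-5-(3,5-dimethoxyphenyl)-3-[(E)-2-phenylethenyl]cyclohept-2-en-1-one | O=C1C=C(/C=C/c2ccccc2)C[C@H](c2cc(OC)cc(OC)c2)CC1 | intermediate
16 | trimethylsilyl dienol ether of 15, {[(4R)-4-(3,5-dimethoxyphenyl)-6-[(E)-2-phenylethenyl]cyclohepta-1,6-dien-1-yl]oxy}trimethylsilane | C[Si](C)(C)OC=1C=C(/C=C/c2ccccc2)C[C@H](c2cc(OC)cc(OC)c2)CC=1 | intermediate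
17 | (5S)-5-(3,5-dimethoxyphenyl)-3-[(E)-2-phenylethenyl]cyclohepta-2,6-dien-1-one | O=C1C=C(/C=C/c2ccccc2)C[C@H](c2cc(OC)cc(OC)c2)C=C1 | intermediate
18 | (3,4-dimethoxyphenyl)magnesium bromide | COc1ccc([Mg]Br)cc1OC | starting material
19 | (5S,6S)-6-(3,4-dimethoxyphenyl)-5-(3,5-dimethoxyphenyl)-3-[(E)-2-phenylethenyl]cyclohept-2-en-1-one (trans-5,6) | O=C1C=C(/C=C/c2ccccc2)C[C@H](c2cc(OC)cc(OC)c2)[C@@H](c2ccc(OC)c(OC)c2)C1 | intermediate
20 | (5S,6S)-6-(3,4-dihydroxyphenyl)-5-(3,5-dihydroxyphenyl)-3-[(E)-2-phenylethenyl]cyclohept-2-en-1-one (trans-5,6) | O=C1C=C(/C=C/c2ccccc2)C[C@H](c2cc(O)cc(O)c2)[C@@H](c2ccc(O)c(O)c2)C1 | target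

**Step count**
Total step count: 8. Longest linear sequence: 8 steps (1 to 20; 10, 12 and 18 are bought).

**Steps most likely to fail**

Step 5 is the most uncertain. The chromate ester of 14 has two allylic termini, and oxidation at the benzylic end would give a phenyl ketone instead of 15. The fallback separates rearrangement from oxidation and sets out from 14. Ph3SiOReO3 (2 mol%, Et2O, 0 °C) equilibrates the allylic alcohols by 1,3-hydroxyl shift towards the most conjugated one, (5R)-5-(3,5-dimethoxyphenyl)-3-[(E)-2-phenylethenyl]cyclohept-2-en-1-ol F4. MnO2 in CH2Cl2 then oxidises this secondary dienyl alcohol, and the fallback comes back to the route at 15.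

Step 7 is next. The seven-membered dienone is flexible, so the anti preference may be modest; the styryl group offers a 1,6-pathway; and the C5 hydrogen of 17 is γ to the new enone and benzylic. The fallback moves stereocontrol from the substrate to the catalyst and sets out from 17. (3,4-Dimethoxyphenyl)boronic acid is added with [Rh(OH)((R)-BINAP)]2 in dioxane/H2O at 35 °C (Hayashi–Miyaura addition); by the same facial model as in step 3 this ligand enantiomer should reinforce anti attack. Aryl–rhodium species add 1,4 to the disubstituted enone only, and the medium is neutral, so C5 should not epimerise. This fallback makes no new compound (none F0) and comes back to the route at 19.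

Step 3 is the third. Dienone 9 is labile, the mono-adduct 11 is itself an enone that can take a second aryl group, and the level of enantioselectivity on this substrate is inferred by analogy. The fallback inverts the order of events and sets out from 9. The lithium reagent 13 (made from 12 as in step 4) is added first to give the symmetric tertiary alcohol 1-[(E)-2-phenylethenyl]cyclohepta-2,6-dien-1-ol F1. (C5H5NH)[CrO3Cl] transposes it oxidatively to 3-[(E)-2-phenylethenyl]cyclohepta-2,4-dien-1-one F2, where both ring alkenes of F1 are equivalent. An iridium/chiral diene catalysed 1,6-addition of 10 (as its boroxine; [IrCl(coe)2]2 as precursor) then places the aryl group on the ring δ-carbon, which is less hindered than the phenyl-bearing styryl terminus, and gives (5R)-5-(3,5-dimethoxyphenyl)-3-[(E)-2-phenylethenyl]cyclohept-3-en-1-one F3. DBU brings the double bond back into conjugation, and the fallback comes back to the route at 15.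

**Further compounds**
F1 | step 3 | 1-[(E)-2-phenylethenyl]cyclohepta-2,6-dien-1-ol | OC1(/C=C/c2ccccc2)C=CCCC=C1
F2 | step 3 | 3-[(E)-2-phenylethenyl]cyclohepta-2,4-dien-1-one | O=C1C=C(/C=C/c2ccccc2)C=CCC1
F3 | step 3 | (5R)-5-(3,5-dimethoxyphenyl)-3-[(E)-2-phenylethenyl]cyclohept-3-en-1-one | O=C1CC(/C=C/c2ccccc2)=C[C@H](c2cc(OC)cc(OC)c2)CC1
F4 | step 5 | (5R)-5-(3,5-dimethoxyphenyl)-3-[(E)-2-phenylethenyl]cyclohept-2-en-1-ol (both C1 epimers) | OC1C=C(/C=C/c2ccccc2)C[C@H](c2cc(OC)cc(OC)c2)CC1
F0 | step 7 | none | none
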